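## Structural features

Diaporindene H (22) is a 1-aryl-2-alkylidene-indane. Ring A (benzene; C3a, C4, C5, C6, C7, C7a) is fused through C3a–C7a to ring B (cyclopentane; C1, C2, C3). C1 is bonded to C8' of ring C, the arene of a 2,3-dihydro-1,4-benzodioxine whose dioxane is ring D (O1', C2', C3', O4'; methyl on C6'; C(CH3)2OH on C2'; O1' sits on C8a', next to C8'). C2 carries an exocyclic, tetrasubstituted isopropylidene group and C3 is CH2. Ring A carries four contiguous substituents: C3 on C3a, C1 on C7a, CHO on C7 and OH on C6, the OH being para to C3a. The two stereocentres, C1 (S) and C2' (S), do not stand next to each other (C8', C8a' and O1' lie between them), and C1 has no neighbouring stereocentre at all because C2 is sp2. C1–H is benzylic to rings A and C and allylic, and the C2=C(CH3)2 bond is skipped with respect to both arenes; acid or strong base would move it into ring B (indene) and erase C1. Other fragile groups are the free salicylaldehyde (aldehyde peri to C1) and the tertiary alcohol. The real difficulty is the crowded 1,2,3,4-tetrasubstituted ring A with the aldehyde wedged between the phenol and C7a, the isolated, triply activated methine C1, and the position of the tetrasubstituted alkene. The key step exploits that O–C6–C5–C4–C3a of ring A is a 2-alkylfuran in disguise and C7(CHO)–C7a an alkynal: a phenol para to the former furan C2 and ortho to a formyl group is what a furan/ynal Diels–Alder adduct gives on aromatisation, and because C3a–C7a is common to rings A and B, forming it intramolecularly closes both rings.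

## Logic of the disconnections

22 ⇒ 20 (through 21). Bonds cut: C3a–C7a and C6–C7, with the C3a–O bond restored so that O, C6, C5, C4 and C3a become a furan. In one sentence: rings A and B of 22 are made together by an intramolecular furan/ynal Diels–Alder–aromatisation of the open-chain 20. The cut is made here because it removes ring A, ring B, the phenol and the aldehyde in one operation and needs no protecting group. The gain is that the indane core falls back to a seven-carbon chain between a furan and a formyl group, with C1 as the only stereocentre to carry. The demand on the forward step is that cycloaddition must outrun prototropic isomerisation of the skipped enynal (C1–H is γ to the ynal) and that the oxa bridge must open towards C6–OH.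

20 ⇒ 18 ⇒ 17. Bonds cut: the C7–CHO bond, then the C–Si bond. The activating and most sensitive group is put on last. The demand is acetylide formation without deprotonation at C1.

17 ⇒ 15 + 16. Bond cut: C3–C(furan), with allylic transposition. The tetrasubstituted alkene is not made by an elimination, whose regiochemistry would be uncertain; it appears regiospecifically when the furyl group enters at the CH2 terminus of a 1,1-dimethylallyl unit. The gain is that the alkene problem becomes an allyl-terminus selectivity with a strong steric bias. The demand is tolerance of the free C2' side-chain alcohol and of the silylalkyne.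

15 ⇒ 13 ⇒ 11. Bonds cut: the two C–CH3 bonds of the carbinol and the C2=CH2 bond. The 2-substituted acrylate 13 comes from the malonyl unit of 11 by decarboxylative methylenation. The demand is that both steps be non-basic, since C1–H of 13 is γ to the acrylate.

11 ⇒ 9 + 10, and 9 ⇒ 7 + 8. Bonds cut: C1–C(alkyne), then the C1=C2 bond of the arylidene. C1 is set here, by catalyst control, in a conjugate alkynylation of an achiral-at-C1 acceptor made in one step from the aldehyde. The demand is facial control by the ligand alone, since C2' is remote.

7 ⇒ 5 + 3, then 5 ⇒ 4 and 3 ⇒ 1 (through 2). Bonds cut: O4'–C3' and O1'–C2'. Ring D is closed by two successive phenoxide substitutions on one chiral C5 epoxy sulfonate. C2' comes from the epoxide carbon with inversion; the epoxide comes from asymmetric epoxidation of 1. The demand is that the non-chelated phenoxide of 5 alkylates first and that the epoxide opens at its secondary carbon.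

## Other disconnections considered

Alternative 1: the C1–C8' bond (the first idea). Rhodium-catalysed enantioselective 1,4-addition of the arylboronic acid A1 to the indenone A2 would give the 3-arylindanone A3; aldol condensation with acetone would then give the isopropylidene ketone A4, and the ketone oxygen would have to be removed. The chosen plan is preferred on three grounds. Ring A of A2, with its four contiguous substituents, still has to be built and protected by stepwise aromatic substitution. In A4 the stereocentre's hydrogen is γ to the enone, so epimerisation and migration of the alkene to the endocyclic indenone are expected. Deoxygenation of a ketone conjugated to the tetrasubstituted alkene passes through allylic intermediates that can move the double bond. The sequence is also longer.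

Alternative 2: the C1–C2 bond, along biogenetic lines. Ionisation of the diarylmethanol A5, which carries an ortho prenyl group, would give a benzhydryl cation; attack by the prenyl alkene closes ring B (Prins-type) and the tertiary cation loses a proton. The chosen plan is preferred because the cation at C1 is planar and only the remote C2' could bias its capture, because proton loss can give the isopropenyl isomer A6 as well as the isopropylidene compound, and because the acid needed can move the alkene into ring B. Ring A must again be made beforehand.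

Alternative 3: the same two rings from the terminal alkyne 18 by the gold-catalysed furan–yne phenol synthesis (a cationic monovalent gold catalyst such as (Ph3P)AuNTf2). That mechanism runs through a cyclopropyl carbenoid and an arene oxide and delivers oxygen to the alkyne-derived carbon. It would give phenol A7 with OH on C7 and no formyl group, and later ortho-formylation would give A8 with CHO on C6. Hydroxyl and formyl would be transposed relative to 22. The Diels–Alder mode with the ynal is the variant whose mechanism leaves oxygen on the furan carbon C6 and the formyl group on C7, and it delivers the aldehyde at its final oxidation level.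

Key step: step 11

Assumptions. (i) ArD stands for the (2S)-2-(2-hydroxypropan-2-yl)-6-methyl-2,3-dihydro-1,4-benzodioxin-8-yl group, bonded through C8'. (ii) 4 is taken as commercial; otherwise it is one step from 2-methoxy-4-methylphenol by ortho-formylation (MgCl2, Et3N, paraformaldehyde). (iii) The sense of induction in step 5 cannot be assigned from first principles; the bisphosphine antipode to be used is the one that delivers the alkynyl group to the Si face of the benzylic carbon of 9.

## Route

Step 1
Reactants: 1 3-methylbut-2-en-1-ol (prenol)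
Product: 3 [(2R)-3,3-dimethyloxiran-2-yl]methyl 3-nitrobenzenesulfonate, via (R)-3,3-dimethylglycidol 2 (not isolated)
Conditions: Ti(OiPr)4 (5 mol%), D-(−)-diethyl tartrate (7 mol%), t-BuOOH (2 equiv), 4 Å MS, CH2Cl2, −20 °C; P(OMe)3; then 3-NO2C6H4SO2Cl, Et3N, DMAP (cat.), −20 → 0 °C; recrystallise
Reagents that add atoms: tert-butyl hydroperoxide CC(C)(C)OO; 3-nitrobenzenesulfonyl chloride O=S(=O)(Cl)c1cccc([N+](=O)[O-])c1
Why: Sharpless asymmetric epoxidation of a primary allylic alcohol; the D-(−)-tartrate directs oxygen to the face that gives the 2R epoxy alcohol (the L-(+) ester gives the 2S series), and the water-soluble, labile 2 is sulfonylated in the same flask so that crystallisation of 3 can raise the enantiomeric purity.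

Step 2
Reactants: 4 2-hydroxy-3-methoxy-5-methylbenzaldehyde
Product: 5 2,3-dihydroxy-5-methylbenzaldehyde
Conditions: BBr3 (2.2 equiv), CH2Cl2, −78 → 0 °C; H2O
Reagents that add atoms: none
Why: Lewis acid cleavage of an aryl methyl ether; the chelated ortho-hydroxy aldehyde is tolerated, as in the standard demethylation of ortho-vanillin.

Step 3
Reactants: 5 2,3-dihydroxy-5-methylbenzaldehyde; 3 [(2R)-3,3-dimethyloxiran-2-yl]methyl 3-nitrobenzenesulfonate
Product: 7 (2S)-2-(2-hydroxypropan-2-yl)-6-methyl-2,3-dihydro-1,4-benzodioxine-8-carbaldehyde (ArD–CHO), via glycidyl aryl ether 6 (not isolated)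
Conditions: NaH (2.1 equiv), DMSO, 20 °C; 3 (1.0 equiv), 20 °C, then 70 °C; H2O
Reagents that add atoms: none
Why: In the dianion the non-chelated C3 phenoxide (future O4') is the more nucleophilic and displaces the sulfonate at the primary carbon (Williamson reaction, epoxide untouched) to give 6; on warming, the C2 phenoxide (future O1') opens the epoxide at its secondary carbon in a 6-exo SN2 reaction, the tertiary carbon being closed to SN2, so C2' is set as S by inversion of the R epoxide.

Step 4
Reactants: 7 ArD–CHO; 8 2,2-dimethyl-1,3-dioxane-4,6-dione (Meldrum's acid)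
Product: 9 5-(ArD-methylidene)-2,2-dimethyl-1,3-dioxane-4,6-dione
Conditions: 8 (1.1 equiv), piperidinium acetate (10 mol%), toluene, 4 Å MS, 50 °C
Reagents that add atoms: none
Why: Knoevenagel condensation of an aromatic aldehyde with a highly acidic methylene compound; the tertiary alcohol does not interfere.

Step 5
Reactants: 9 5-(ArD-methylidene)-2,2-dimethyl-1,3-dioxane-4,6-dione; 10 ethynyltrimethylsilane
Product: 11 5-[(1R)-1-ArD-3-(trimethylsilyl)prop-2-yn-1-yl]-2,2-dimethyl-1,3-dioxane-4,6-dione
Conditions: 10 (4 equiv), Rh(acac)(C2H4)2 (5 mol%), DTBM-SEGPHOS (6 mol%, antipode as in assumption iii), 1,4-dioxane, 60 °C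
Reagents that add atoms: none
Why: Rhodium-catalysed enantioselective conjugate alkynylation of an arylidene Meldrum's acid with a silylacetylene (alkynylrhodium insertion, then protonolysis of the rhodium enolate; the silyl group suppresses alkyne dimerisation); C1 is set by the chiral bisphosphine, alkynyl delivery to the Si face giving 1R in 11, which is the spatial arrangement of C1 (S) in 22.

Step 6
Reactants: 11 5-[(1R)-1-ArD-3-(trimethylsilyl)prop-2-yn-1-yl]-2,2-dimethyl-1,3-dioxane-4,6-dione
Product: 13 methyl (3S)-3-ArD-2-methylidene-5-(trimethylsilyl)pent-4-ynoate, via Mannich base 12 (not isolated)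
Conditions: CH2=NMe2+ I− (2.5 equiv), MeOH, 65 °C
Reagents that add atoms: N,N-dimethylmethyleneiminium iodide C=[N+](C)C.[I-]; methanol CO
Why: Mannich reaction at the acidic C5–H gives 12; methanolysis with loss of acetone and decarboxylative elimination of dimethylamine then give the 2-substituted acrylate (a known conversion of monosubstituted Meldrum's acids); the amine leaves as its hydroiodide, so the medium stays non-basic and C1–H, now γ to the acrylate, is not removed (the descriptor changes to S only through the sequence rule).

Step 7
Reactants: 13 methyl (3S)-3-ArD-2-methylidene-5-(trimethylsilyl)pent-4-ynoate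
Product: 15 (4R)-4-ArD-2-methyl-3-methylidene-6-(trimethylsilyl)hex-5-yn-2-ol, via methyl ketone 14 (not isolated)
Conditions: MeLi (5 equiv), CeCl3 (5 equiv, dried), THF, −78 → −40 °C; H2O
Reagents that add atoms: methyllithium [Li]C
Why: Double 1,2-addition of the organocerium reagent to the ester through the more reactive enone 14; the weakly basic cerium reagent avoids conjugate addition and γ-deprotonation at C1, and one equivalent is consumed by the free hydroxyl group.

Step 8
Reactants: 15 (4R)-4-ArD-2-methyl-3-methylidene-6-(trimethylsilyl)hex-5-yn-2-ol; 16 furan-2-ylboronic acid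
Product: 17 (3R)-3-ArD-4-(furan-2-ylmethyl)-5-methyl-1-(trimethylsilyl)hex-4-en-1-yne
Conditions: 16 (2 equiv), Pd(PPh3)4 (5 mol%), 1,4-dioxane, 80 °C
Reagents that add atoms: none
Why: Palladium-catalysed allyl–aryl coupling of a free tertiary allylic alcohol with an arylboronic acid (Suzuki–Miyaura coupling through a Tsuji–Trost π-allyl complex); the boronic acid activates the allylic hydroxyl, zerovalent palladium ionises it, and the furyl group is delivered to the unsubstituted CH2 terminus, which places the double bond regiospecifically as C2=C(CH3)2; the non-allylic tertiary alcohol is inert.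

Step 9
Reactants: 17 (3R)-3-ArD-4-(furan-2-ylmethyl)-5-methyl-1-(trimethylsilyl)hex-4-en-1-yne
Product: 18 (3R)-3-ArD-4-(furan-2-ylmethyl)-5-methylhex-4-en-1-yne
Conditions: K2CO3 (0.5 equiv), MeOH, 0 → 20 °C
Reagents that add atoms: none
Why: Methanolysis of the C(sp)–Si bond; methoxide is far too weak a base to remove C1–H of the skipped enyne.

Step 10
Reactants: 18 (3R)-3-ArD-4-(furan-2-ylmethyl)-5-methylhex-4-en-1-yne
Product: 20 (4R)-4-ArD-5-(furan-2-ylmethyl)-6-methylhept-5-en-2-ynal, via dilithium acetylide alkoxide 19 (not isolated)
Conditions: n-BuLi (2.1 equiv), THF, −78 °C; DMF (3 equiv), −78 → 0 °C; inverse quench into aq. KH2PO4, 0 °C; used at once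
Reagents that add atoms: N,N-dimethylformamide CN(C)C=O
Why: O–H and C(sp)–H are deprotonated much faster than C1–H, and the lithium acetylide is formylated by DMF; the inverse quench into phosphate buffer frees the ynal without exposing it to free dimethylamine, which could add to it or isomerise it.

Step 11
Reactants: 20 (4R)-4-ArD-5-(furan-2-ylmethyl)-6-methylhept-5-en-2-ynal
Product: 22 Diaporindene H, (1S)-6-hydroxy-1-ArD-2-(propan-2-ylidene)-2,3-dihydro-1H-indene-7-carbaldehyde, via oxa-bridged cycloadduct 21 (not isolated)
Conditions: Me2AlCl (3 equiv), CH2Cl2 (0.01 M), −78 → −20 °C; aq. potassium sodium tartrate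
Reagents that add atoms: none
Why: Intramolecular Diels–Alder reaction of a furan with a tethered, carbonyl-activated alkyne followed by aromatisation of the 7-oxanorbornadiene to a phenol (closest known type: Lewis acid promoted furan/ynone cycloaddition–aromatisation). Me2AlCl binds the aldehyde and lowers the LUMO of the C7≡C7a unit, and the furan (C3a, C4, C5, C6) adds across it; allylic strain from the isopropylidene methyl groups turns the alkynyl group on C1 and the furyl group on C3 out of the alkene plane and towards each other, so the three-atom tether is preorganised. Ring B closes by the C3a–C7a bond (five-membered ring, exo attack of the furan carbon on the alkyne carbon attached to C1) and ring A by the same bond plus C6–C7 (six-membered ring of the [4+2] adduct 21). Aluminium-assisted heterolysis of the C3a–O bond of 21 gives a tertiary, allylic cation that is the arenium ion of the product, and loss of H from C6 gives the phenol; the other mode (C6–O cleavage) leaves oxygen on the quaternary C3a and cannot aromatise, so oxygen ends on C6, ortho to the formyl group and para to C3a. No surviving stereocentre is created: the two bridgehead carbons of 21 become sp2, so either facial diastereomer of 21 converges on 22. C1 is carried through unchanged because no bond to it is made or broken and the medium is aprotic and non-basic (the hydroxyl groups release methane, not HCl), which matters because C1–H of 20 is γ to the ynal. The selectivity needed is cycloaddition before prototropic isomerisation of the skipped enynal and the correct opening of the oxa bridge; low temperature, high dilution and the substitution pattern of 21 should secure both.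

## Compound list

1 | 3-methylbut-2-en-1-ol (prenol) | CC(C)=CCO | starting material
2 | (R)-(3,3-dimethyloxiran-2-yl)methanol | CC1(C)O[C@@H]1CO | intermediate
3 | [(2R)-3,3-dimethyloxiran-2-yl]methyl 3-nitrobenzenesulfonate | CC1(C)O[C@@H]1COS(=O)(=O)c1cccc([N+](=O)[O-])c1 | intermediate
4 | 2-hydroxy-3-methoxy-5-methylbenzaldehyde | COc1cc(C)cc(C=O)c1O | starting material
5 | 2,3-dihydroxy-5-methylbenzaldehyde | Cc1cc(O)c(O)c(C=O)c1 | intermediate
6 | 3-{[(2R)-3,3-dimethyloxiran-2-yl]methoxy}-2-hydroxy-5-methylbenzaldehyde (present as its sodium phenoxide) | O=Cc1cc(C)cc(OC[C@H]2OC2(C)C)c1O | intermediate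
7 | (2S)-2-(2-hydroxypropan-2-yl)-6-methyl-2,3-dihydro-1,4-benzodioxine-8-carbaldehyde (ArD–CHO) | O=Cc1cc(C)cc2c1O[C@H](C(C)(C)O)CO2 | intermediate
8 | 2,2-dimethyl-1,3-dioxane-4,6-dione (Meldrum's acid) | CC1(C)OC(=O)CC(=O)O1 | starting material
9 | 5-(ArD-methylidene)-2,2-dimethyl-1,3-dioxane-4,6-dione | CC1(C)OC(=O)C(=Cc2cc(C)cc3c2O[C@H](C(C)(C)O)CO3)C(=O)O1 | intermediate
10 | ethynyltrimethylsilane | C#C[Si](C)(C)C | starting material
11 | 5-[(1R)-1-ArD-3-(trimethylsilyl)prop-2-yn-1-yl]-2,2-dimethyl-1,3-dioxane-4,6-dione | C[Si](C)(C)C#C[C@H](C1C(=O)OC(C)(C)OC1=O)c1cc(C)cc2c1O[C@H](C(C)(C)O)CO2 | intermediate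
12 | 5-[(1S)-1-ArD-3-(trimethylsilyl)prop-2-yn-1-yl]-5-[(dimethylamino)methyl]-2,2-dimethyl-1,3-dioxane-4,6-dione (Mannich base) | C[Si](C)(C)C#C[C@H](C1(CN(C)C)C(=O)OC(C)(C)OC1=O)c1cc(C)cc2c1O[C@H](C(C)(C)O)CO2 | intermediate
13 | methyl (3S)-3-ArD-2-methylidene-5-(trimethylsilyl)pent-4-ynoate | C[Si](C)(C)C#C[C@H](C(=C)C(=O)OC)c1cc(C)cc2c1O[C@H](C(C)(C)O)CO2 | intermediate
14 | (4S)-4-ArD-3-methylidene-6-(trimethylsilyl)hex-5-yn-2-one | C[Si](C)(C)C#C[C@H](C(=C)C(C)=O)c1cc(C)cc2c1O[C@H](C(C)(C)O)CO2 | intermediate
15 | (4R)-4-ArD-2-methyl-3-methylidene-6-(trimethylsilyl)hex-5-yn-2-ol | C[Si](C)(C)C#C[C@H](C(=C)C(C)(C)O)c1cc(C)cc2c1O[C@H](C(C)(C)O)CO2 | intermediate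
16 | furan-2-ylboronic acid | OB(O)c1ccco1 | starting material
17 | (3R)-3-ArD-4-(furan-2-ylmethyl)-5-methyl-1-(trimethylsilyl)hex-4-en-1-yne | C[Si](C)(C)C#C[C@H](C(Cc1ccco1)=C(C)C)c1cc(C)cc2c1O[C@H](C(C)(C)O)CO2 | intermediate
18 | (3R)-3-ArD-4-(furan-2-ylmethyl)-5-methylhex-4-en-1-yne | C#C[C@H](C(Cc1ccco1)=C(C)C)c1cc(C)cc2c1O[C@H](C(C)(C)O)CO2 | intermediate
19 | dilithium salt of 18 (lithium acetylide and lithium tertiary alkoxide) | [Li]C#C[C@H](C(Cc1ccco1)=C(C)C)c1cc(C)cc2c1O[C@H](C(C)(C)O[Li])CO2 | intermediate
20 | (4R)-4-ArD-5-(furan-2-ylmethyl)-6-methylhept-5-en-2-ynal | O=CC#C[C@H](C(Cc1ccco1)=C(C)C)c1cc(C)cc2c1O[C@H](C(C)(C)O)CO2 | intermediate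
21 | oxa-bridged cycloadduct: 3-formyl-7-oxabicyclo[2.2.1]hepta-2,5-diene whose C1 and C2 are spanned by CH2–C(=CMe2)–CH(ArD); the ArD-bearing carbon as in 20, bridgeheads as either facial diastereomer | O=CC1=C2[C@@H](c3cc(C)cc4c3O[C@H](C(C)(C)O)CO4)C(=C(C)C)CC25C=CC1O5 | intermediate
22 | Diaporindene H, (1S)-6-hydroxy-1-ArD-2-(propan-2-ylidene)-2,3-dihydro-1H-indene-7-carbaldehyde | CC(C)=C1Cc2ccc(O)c(C=O)c2[C@H]1c1cc(C)cc2c1O[C@H](C(C)(C)O)CO2 | target

## Step count and least certain steps

Total: 11 steps. Longest linear sequence: 10 steps (4 → 5 → 7 → 9 → 11 → 13 → 15 → 17 → 18 → 20 → 22); step 1 is the one-step side branch.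

Step 11 (key step). What may go wrong:
- prototropic isomerisation of the skipped enynal to the allenal before cycloaddition, which would erase C1;
- methyl transfer from aluminium to the aldehyde;
- a reversible cycloaddition with slow aromatisation;
- oligomerisation of the ynal.

The first variation is plain heating of 20 in toluene (80–110 °C, high dilution). The fallback changes the dienophile and the oxidation-state plan. It sets out from 18: C-acylation of its acetylide (n-BuLi, then ClCO2Me, −78 °C) should give the methyl ynoate F1, which is less electrophilic and less acidic at C1. Thermal furan/ynoate Diels–Alder–aromatisation (toluene, 110 °C) should give the methyl salicylate F2. Reduction with LiAlH4 would give the benzylic alcohol F3, and MnO2 would oxidise it to the aldehyde. The fallback rejoins the route at 22.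

Step 8. What may go wrong: protodeboronation of the furylboronic acid at 80 °C; β-hydride elimination from the π-allyl complex to a 1,3-diene; slow ionisation of the hindered alcohol. The fallback sets out from 15: n-BuLi (2.1 equiv) and ClCO2Me would give the bis(methyl carbonate) F4. Its allylic carbonate is ionised by Pd(PPh3)4 at 20 °C and coupled with 2-furylzinc chloride (Negishi coupling) to give the furfuryl enyne carbonate F5. K2CO3 in MeOH at 40 °C then removes both the C-silyl group and the remaining carbonate. The fallback rejoins the route at 18.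

Step 5. What may go wrong: low reactivity or poor facial selectivity because of the ortho-alkoxy substituent on ring C; a mismatch between the catalyst and the chiral substrate; competing alkyne oligomerisation. The fallback sets out from 9 and gives up catalyst control: uncatalysed 1,4-addition of [(trimethylsilyl)ethynyl]magnesium bromide (THF, −40 °C) should give 11 together with its C1 epimer F6. The two are diastereomers because of C2' and would be separated by crystallisation or chromatography. The fallback rejoins the route at 11.

Step 10. What may go wrong: amine-induced isomerisation of the ynal to the allenal or conjugate addition of dimethylamine during hydrolysis of the hemiaminal; partial deprotonation at C1 by excess base. The fallback sets out from 18: the acetylide (EtMgBr, THF) is hydroxymethylated with paraformaldehyde to the propargylic alcohol F7. Oxidation with MnO2 in CH2Cl2 then gives the ynal under neutral conditions. The fallback rejoins the route at 20.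

Step 6. What may go wrong: slow Mannich reaction at the hindered C5; loss of the C-silyl group in hot methanol; migration of the new double bond into conjugation with ring C and the alkyne. The fallback sets out from 11 and separates the events: methanolysis (MeOH, 65 °C) should give the malonic half ester F8, which is isolated. A decarboxylative Mannich methylenation at 20 °C (aqueous CH2O, Et2NH) then gives the acrylate. The fallback rejoins the route at 13.

## Further compounds

F1 | step 11 | methyl (4R)-4-ArD-5-(furan-2-ylmethyl)-6-methylhept-5-en-2-ynoate | COC(=O)C#C[C@H](C(Cc1ccco1)=C(C)C)c1cc(C)cc2c1O[C@H](C(C)(C)O)CO2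
F2 | step 11 | methyl (1S)-6-hydroxy-1-ArD-2-(propan-2-ylidene)-2,3-dihydro-1H-indene-7-carboxylate | CC(C)=C1Cc2ccc(O)c(C(=O)OC)c2[C@H]1c1cc(C)cc2c1O[C@H](C(C)(C)O)CO2
F3 | step 11 | (1S)-7-(hydroxymethyl)-1-ArD-2-(propan-2-ylidene)-2,3-dihydro-1H-inden-6-ol | CC(C)=C1Cc2ccc(O)c(CO)c2[C@H]1c1cc(C)cc2c1O[C@H](C(C)(C)O)CO2
F4 | step 8 | bis(methyl carbonate) of 15 (both tertiary hydroxyl groups as OCO2Me; 4R) | C[Si](C)(C)C#C[C@H](C(=C)C(C)(C)OC(=O)OC)c1cc(C)cc2c1O[C@H](C(C)(C)OC(=O)OC)CO2
F5 | step 8 | methyl carbonate of 17 (C2' side-chain hydroxyl as OCO2Me; 3R) | C[Si](C)(C)C#C[C@H](C(Cc1ccco1)=C(C)C)c1cc(C)cc2c1O[C@H](C(C)(C)OC(=O)OC)CO2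
F6 | step 5 | 5-[(1S)-1-ArD-3-(trimethylsilyl)prop-2-yn-1-yl]-2,2-dimethyl-1,3-dioxane-4,6-dione (C1 epimer of 11) | C[Si](C)(C)C#C[C@@H](C1C(=O)OC(C)(C)OC1=O)c1cc(C)cc2c1O[C@H](C(C)(C)O)CO2
F7 | step 10 | (4R)-4-ArD-5-(furan-2-ylmethyl)-6-methylhept-5-en-2-yn-1-ol | OCC#C[C@H](C(Cc1ccco1)=C(C)C)c1cc(C)cc2c1O[C@H](C(C)(C)O)CO2
F8 | step 6 | 2-[(1R)-1-ArD-3-(trimethylsilyl)prop-2-yn-1-yl]-3-methoxy-3-oxopropanoic acid (malonic half ester, either configuration at C2) | C[Si](C)(C)C#C[C@H](C(C(=O)O)C(=O)OC)c1cc(C)cc2c1O[C@H](C(C)(C)O)CO2
A1 | alternative 1 | [(2S)-2-(2-hydroxypropan-2-yl)-6-methyl-2,3-dihydro-1,4-benzodioxin-8-yl]boronic acid | OB(O)c1cc(C)cc2c1O[C@H](C(C)(C)O)CO2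
A2 | alternative 1 | 5-(benzyloxy)-4-(dimethoxymethyl)-1H-inden-1-one | O=C1C=Cc2c1ccc(OCc1ccccc1)c2C(OC)OC
A3 | alternative 1 | (3S)-3-ArD-5-(benzyloxy)-4-(dimethoxymethyl)-2,3-dihydro-1H-inden-1-one | O=C1C[C@H](c3cc(C)cc4c3O[C@H](C(C)(C)O)CO4)c2c1ccc(OCc1ccccc1)c2C(OC)OC
A4 | alternative 1 | (3S)-3-ArD-5-(benzyloxy)-4-(dimethoxymethyl)-2-(propan-2-ylidene)-2,3-dihydro-1H-inden-1-one | O=C1C(=C(C)C)[C@H](c3cc(C)cc4c3O[C@H](C(C)(C)O)CO4)c2c1ccc(OCc1ccccc1)c2C(OC)OC
A5 | alternative 2 | [2-(dimethoxymethyl)-3-(methoxymethoxy)-6-(3-methylbut-2-en-1-yl)phenyl](ArD)methanol (either carbinol configuration) | CC(C)=CCc1ccc(OCOC)c(C(OC)OC)c1C(O)c1cc(C)cc2c1O[C@H](C(C)(C)O)CO2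
A6 | alternative 2 | 7-(dimethoxymethyl)-6-(methoxymethoxy)-1-ArD-2-(prop-1-en-2-yl)-2,3-dihydro-1H-indene (isopropenyl isomer, mixture at C1 and C2) | C=C(C)C1Cc2ccc(OCOC)c(C(OC)OC)c2C1c1cc(C)cc2c1O[C@H](C(C)(C)O)CO2
A7 | alternative 3 | (1R)-1-ArD-2-(propan-2-ylidene)-2,3-dihydro-1H-inden-7-ol | CC(C)=C1Cc2cccc(O)c2[C@H]1c1cc(C)cc2c1O[C@H](C(C)(C)O)CO2
A8 | alternative 3 | (1R)-7-hydroxy-1-ArD-2-(propan-2-ylidene)-2,3-dihydro-1H-indene-6-carbaldehyde | CC(C)=C1Cc2ccc(C=O)c(O)c2[C@H]1c1cc(C)cc2c1O[C@H](C(C)(C)O)CO2
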